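## Analysis of the target

Locants used throughout: C1 is the ring sp2 carbon that bears the exocyclic carbon C7, C2 is the vinylic CH, C3 to C6 follow around the ring, and every oxygen takes the number of its carbon.

- **Ring and stereocentres.** The target 9 has one carbocycle, the cyclohexene ring C1–C6 with the alkene C1=C2. It carries C7H2OBz on C1 and four contiguous oxygenated stereocentres, 3S,4R,5R,6R.
- **Relative configuration.** O3/O4 and O4/O5 are trans and O5/O6 are cis. In the favoured half-chair O3, O4 and O5 are therefore (pseudo)equatorial and O6 is pseudoaxial, which is the pattern of a carba-β-galactose.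
- **Acylation pattern.** Only the primary O7 and the secondary O5 carry benzoyl groups, while O3, O4 and O6 are free. Five hydroxyls of similar reactivity must be told apart.
- **Sensitive groups.** The O5 benzoate lies between two free hydroxyls and can migrate under base. The C3–O, C6–O and C7–O bonds are allylic and can ionise in acid. The ring can aromatise by loss of water or benzoic acid.
- **What is hard.** The seven-carbon skeleton is trivial. The difficulty is density: every ring carbon is functionalised, the absolute configuration must be set, and two of five oxygens must be acylated.
- **The feature that invites the strategy.** Ring C1–C6 with C7 is the skeleton of a benzoic ester. The cis pair O5/O6 sits on the meta carbon C5 and the ortho carbon C6, next to the substituted sp2 carbon C1, and C1=C2 with C3–C4 is what remains of a conjugated diene. This is the substitution pattern, in the correct absolute sense, of the ortho,meta cis-dihydrodiol made from a monosubstituted benzene by a Rieske arene dioxygenase of the toluene dioxygenase class.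

## Retrosynthetic reasoning

**9 to 7 through 8.** The two acyl–oxygen bonds at O7 and O5 are cut last, which leads to the unprotected pentaol 7. The esters are not carried through the route because they would not survive the hydride and hydroxide steps. Compound 7 also holds its own code: O7 is the only primary hydroxyl, O5/O6 is the only cis-vicinal pair, and O5 is the equatorial member of that pair. This removes every orthogonal protecting group. The forward reaction has to acylate two hydroxyls out of five.

**7 to 5 through 6.** The C3–O3 bond is cut and the isopropylidene acetal on O5/O6 is put back, which gives the vinyl oxirane 5.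
- C3 is chosen over C4 because it is allylic and far from the acetal. C4 is shielded on the face from which a nucleophile must approach.
- The trans relation O3/O4 then follows from one inversion.
- The forward reaction must be a clean SN2 opening at C3, followed by acetal hydrolysis in the same flask.

**5 to 4.** C7 is returned to the ester oxidation level. No skeletal bond is cut. The ester is wanted earlier in the route, where it deactivates C1=C2 and makes the arene a good enzyme substrate. The forward reaction is an ester reduction that must leave the oxirane untouched.

**4 to 3.** Both C–O bonds of the oxirane at C3 and C4 are cut, which gives the dienoate 3. The disconnection lies on C3=C4 because this is the electron-richer alkene of a 2,4-dienoate. The acetal on the lower face steers a peracid to the upper face, so C3 and C4 are derived from C5 and C6 by substrate control.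

**3 to 2.** The acetal is removed. Its forward task is twofold: it turns the two hydroxyls from syn-directing groups into a steric shield, and it protects the diol from dehydration.

**2 to 1, the key disconnection.** The C5–O5 and C6–O6 bonds are cut together and the ring is rearomatised to the flat, achiral, commercial ester 1.
- The step forms two C–O bonds, sets two stereocentres in absolute terms, and leaves a polarised diene that encodes C3 and C4.
- The precursor has no stereocentre and no sp3 ring carbon.
- The forward reaction must add both oxygen atoms of one dioxygen to one face of one ortho,meta edge and stop there. Only an enzyme does this.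

## Alternatives that were turned down

**Alternative 1:** the textbook route cuts C1=C2. The second-generation Grubbs catalyst would close the acyclic 1,7-diene A1, whose C3–C6 stereotetrad comes from a hexose chain.
- The ring closure creates no stereocentre and no C–O bond, so all four stereocentres and five differentiated oxygens must be built in an open chain.
- At least one of C3 or C6 would come from addition of an alkenyl metal to an α-alkoxy aldehyde, where acyclic 1,2-induction is uncertain.
- The 1,1-disubstituted alkene next to the branched C6 is a slow metathesis partner.
- Three temporary groups on O3, O4 and O6 must be orthogonal to two benzoates that can migrate along a flexible polyol.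
- The step count would be well over twice that of the chosen route.

**Alternative 2:** this route cuts C6–O6 as a C–H oxidation and inverts C3, starting from (−)-shikimic acid A2. That acid already has C1=C2, C7 and the correct C4 and C5. The key step would be allylic oxidation at C6 of a protected 3-epi ester, on the way to the tetrol ester A3.
- The C6 methylene is allylic on the α-carbon side of an enoate, so hydrogen abstraction or an ene reaction there is electronically disfavoured against C3–H.
- The new oxygen must enter cis to the neighbouring O5, which is the more hindered face.
- The Mitsunobu inversion at the allylic C3 carries an SN2′ risk.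
- Each correction needs its own protecting-group pattern, and the chiral pool supplies only two of the four stereocentres.

**Alternative 3:** this is a biomimetic route. Benzoate would open the meta,para arene oxide A4 at C5 to give the trans hydroxy benzoate diene A5. Singlet oxygen would then add across C3 and C6 in a [4+2] reaction to give the endoperoxide A6. Reduction of the O–O bond would give the target with the O5 benzoate already in place.
- The idea avoids any selective acylation.
- A4 would racemise through electrocyclic ring opening and closure, and it would isomerise by the NIH shift under the acid that the opening needs.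
- There is no practical enantioselective access to A4.
- A5 carries O4 on one face and O5 on the other, so the dienophile sees two similar faces. Attack on the wrong face puts the cis pair at O3/O4 instead of O5/O6.
- A5 can also aromatise by loss of benzoic acid.

Key step: step 1

Assumption: the recombinant whole-cell catalyst that expresses toluene dioxygenase is treated as an obtainable reagent, not as a starting material.

## Route

Step 1
Reactants: 1 methyl benzoate
Product: 2 methyl (5S,6R)-5,6-dihydroxycyclohexa-1,3-diene-1-carboxylate
Conditions: E. coli JM109(pDTG601A) whole cells (toluene dioxygenase, IPTG-induced), air, glucose feed (NADH regeneration), mineral salts medium pH 6.8, 30 °C; EtOAc extraction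
Reagents that add atoms: dioxygen, O=O
Why: This is an arene cis-dihydroxylation by a Rieske non-heme iron dioxygenase of the toluene dioxygenase class: the mononuclear ferrous centre binds O2, receives two electrons from NADH through the reductase and ferredoxin components, and hands both oxygen atoms to one face of the C5–C6 edge of the bound arene, so the sextet is broken and the cis relation O5/O6 follows from the mechanism. The closest known reaction type is the whole-cell oxidation of monosubstituted benzenes, short-chain alkyl benzoates included, to ortho,meta cis-dihydrodiols. No ring is closed; the existing ring C1–C6 is dearomatised to the C1=C2–C3=C4 diene. C5 and C6 are set together by the active site, which holds the substituent on C1 in a hydrophobic pocket and so presents only one of the two enantiotopic ortho,meta edges and one face to iron; this sense (5S,6R) is the one the target needs at both centres. The selectivity required is ortho,meta attack instead of ipso,ortho or meta,para attack, and no second oxidation; the first is a property of this enzyme class with small substituents such as CO2Me, and the second is secured because the host lacks the diol dehydrogenase that would lead on to a catechol. The ester also retards acid-catalysed dehydration of 2, since it destabilises the cation on that path. No small reagent dihydroxylates one edge of a benzoate ring enantioselectively and stops there.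

Step 2
Reactants: 2 methyl (5S,6R)-5,6-dihydroxycyclohexa-1,3-diene-1-carboxylate
Product: 3 methyl (3aR,7aS)-2,2-dimethyl-3a,7a-dihydro-1,3-benzodioxole-4-carboxylate (the O5,O6-isopropylidene acetal of 2)
Conditions: 2,2-dimethoxypropane, p-TsOH·H2O (cat.), CH2Cl2, 0 °C to rt; used promptly
Reagents that add atoms: 2,2-dimethoxypropane, COC(C)(C)OC
Why: This is an acid-catalysed transacetalisation of a cis-1,2-diol to the cis-fused dioxolane, and no stereocentre is touched. The acetal removes the syn-directing hydroxyls and covers the lower ring face for step 3.

Step 3
Reactants: 3 methyl (3aR,7aS)-2,2-dimethyl-3a,7a-dihydro-1,3-benzodioxole-4-carboxylate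
Product: 4 methyl (3R,4R,5R,6R)-3,4-epoxy-5,6-(isopropylidenedioxy)cyclohex-1-ene-1-carboxylate (oxirane on the face opposite to the acetal)
Conditions: mCPBA, CH2Cl2–phosphate buffer (pH 8), 0 °C to rt
Reagents that add atoms: mCPBA, OOC(=O)c1cccc(Cl)c1
Why: In this Prilezhaev epoxidation of a 2,4-dienoate the electrophilic peracid takes the γ,δ-alkene C3=C4, because C1=C2 is deactivated by direct conjugation with the ester. C3 and C4 are set by the acetal on C5/C6, which blocks the lower face, so the oxygen should be delivered anti.

Step 4
Reactants: 4 methyl (3R,4R,5R,6R)-3,4-epoxy-5,6-(isopropylidenedioxy)cyclohex-1-ene-1-carboxylate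
Product: 5 [(3R,4R,5R,6R)-3,4-epoxy-5,6-(isopropylidenedioxy)cyclohex-1-en-1-yl]methanol
Conditions: DIBAL-H (2.5 equiv), CH2Cl2, −78 °C; aq. Rochelle salt
Reagents that add atoms: none
Why: This is a 1,2-reduction of an α,β-unsaturated ester to the allylic alcohol, a standard operation on γ,δ-epoxy enoates. At −78 °C the ester carbonyl should react much faster than the oxirane, and no stereocentre is touched.

Step 5
Reactants: 5 [(3R,4R,5R,6R)-3,4-epoxy-5,6-(isopropylidenedioxy)cyclohex-1-en-1-yl]methanol
Product: 7 (3S,4R,5R,6R)-1-(hydroxymethyl)cyclohex-1-ene-3,4,5,6-tetrol, via triol acetonide 6 (not isolated)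
Conditions: 0.5 M aq. KOH, 1,4-dioxane, 80 °C; then Dowex 50WX8 (H+ form), H2O, 40 °C; filtration, lyophilisation
Reagents that add atoms: water, O
Why: Hydroxide, which is regenerated and so acts catalytically, opens the vinyl oxirane by SN2 attack at the allylic C3 from the lower face; the same trajectory at C4 is shielded by the adjacent acetal, so inversion at C3 gives O3 down and O4 up, the trans relation of the target. The acidic resin then hydrolyses the acetal and takes up the potassium ions, so the pentaol should be obtained salt-free. Compound 5 holds no base-labile group and no hydroxyl placed for epoxide migration.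

Step 6
Reactants: 7 (3S,4R,5R,6R)-1-(hydroxymethyl)cyclohex-1-ene-3,4,5,6-tetrol
Product: 9 [(3S,4R,5R,6R)-5-(benzoyloxy)-3,4,6-trihydroxycyclohex-1-en-1-yl]methyl benzoate, via 7-O-monobenzoate 8 (not isolated)
Conditions: BzCl (1.0 equiv), 2,4,6-collidine, MeCN–DMF, −40 °C; then Ph2BOCH2CH2NH2 (10 mol %), i-Pr2NEt, BzCl (1.1 equiv), rt; mildly acidic work-up
Reagents that add atoms: benzoyl chloride, O=C(Cl)c1ccccc1
Why: The first stage uses the intrinsic preference of an acyl chloride with a hindered pyridine base for the only primary hydroxyl O7. The second stage is the diarylborinic-acid-catalysed regioselective acylation of cis-1,2-diols known from galacto-configured pyranosides: the catalyst forms a tetracoordinate borinate only with the single cis-vicinal pair O5/O6, and the equatorial O5 is the oxygen that is acylated. The pseudoaxial O6, flanked by C1 and C5, stays free as the anchor, and no stereocentre is touched.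

## Compound list

1 | methyl benzoate | COC(=O)c1ccccc1 | starting material
2 | methyl (5S,6R)-5,6-dihydroxycyclohexa-1,3-diene-1-carboxylate | COC(=O)C1=CC=C[C@H](O)[C@@H]1O | intermediate
3 | methyl (3aR,7aS)-2,2-dimethyl-3a,7a-dihydro-1,3-benzodioxole-4-carboxylate | COC(=O)C1=CC=C[C@@H]2OC(C)(C)O[C@H]12 | intermediate
4 | methyl (3R,4R,5R,6R)-3,4-epoxy-5,6-(isopropylidenedioxy)cyclohex-1-ene-1-carboxylate | COC(=O)C1=C[C@H]3O[C@H]3[C@@H]2OC(C)(C)O[C@H]12 | intermediate
5 | [(3R,4R,5R,6R)-3,4-epoxy-5,6-(isopropylidenedioxy)cyclohex-1-en-1-yl]methanol | OCC1=C[C@H]3O[C@H]3[C@@H]2OC(C)(C)O[C@H]12 | intermediate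
6 | (3S,4R,5S,6R)-1-(hydroxymethyl)-5,6-(isopropylidenedioxy)cyclohex-1-ene-3,4-diol (triol acetonide, not isolated) | OCC1=C[C@H](O)[C@@H](O)[C@@H]2OC(C)(C)O[C@H]12 | intermediate
7 | (3S,4R,5R,6R)-1-(hydroxymethyl)cyclohex-1-ene-3,4,5,6-tetrol | OCC1=C[C@H](O)[C@@H](O)[C@H](O)[C@@H]1O | intermediate
8 | [(3S,4R,5R,6R)-3,4,5,6-tetrahydroxycyclohex-1-en-1-yl]methyl benzoate (7-O-monobenzoate, not isolated) | O=C(OCC1=C[C@H](O)[C@@H](O)[C@H](O)[C@@H]1O)c1ccccc1 | intermediate
9 | [(3S,4R,5R,6R)-5-(benzoyloxy)-3,4,6-trihydroxycyclohex-1-en-1-yl]methyl benzoate | O=C(OCC1=C[C@H](O)[C@@H](O)[C@H](OC(=O)c2ccccc2)[C@@H]1O)c1ccccc1 | target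

## Step count and least certain steps

Total step count: 6. Longest linear sequence: 6 (1 to 9).

**Step 1 (key step).**
- *Risk:* low productivity. The substrate is toxic to the cells, host esterases can hydrolyse the methyl ester, and the diol can dehydrate with rearomatisation during extraction and concentration.
- *Fallback:* no numbered compound precedes the key step, so the fallback replaces 1 by commercial iodobenzene F1 and comes back to the route at 3.
  - The same enzyme class oxidises this substrate, one of its best accepted, to (1S,2S)-3-iodocyclohexa-3,5-diene-1,2-diol F2.
  - Acetalisation as in step 2 gives the iodo acetonide F3.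
  - The C1–C7 bond is made only then, by alkoxycarbonylation of the alkenyl iodide (CO, MeOH, Et3N, Pd(OAc)2, PPh3), which delivers 3.
  - The approach changes in that C7 is attached after the dearomatisation and is not carried through it.

**Step 6.**
- *Risk:* incomplete site discrimination. The sparingly soluble pentaol may be over-acylated in the first stage, O4 or O3 may compete in the second, and base may promote migration of the benzoyl group from O5 to a neighbouring oxygen.
- *Fallback:* it sets out from 5 and comes back at 8, which is then isolated, and from there reaches 9.
  - The single hydroxyl of 5 is benzoylated (BzCl, pyridine) to the epoxy benzoate F4, where no selection is needed.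
  - Acid-catalysed hydrolysis (HClO4 cat., THF–H2O, then warm aq. AcOH) opens the oxirane at C3 and removes the acetal to give 8.
  - Bu2SnO converts 8 into the 5,6-O-dibutylstannylene acetal F5, a stoichiometric covalent template on the cis pair. It takes one equivalent of BzCl at the equatorial O5 to give 9.

**Step 3.**
- *Risk:* slow oxygen transfer to the electron-poor dienoate. Diels–Alder dimerisation of the diene, and opening of the vinyl oxirane by the carboxylic acid formed, could then compete.
- *Fallback:* it sets out from 3 and comes back at 6, which is then isolated and treated with the acidic resin as in step 5.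
  - Catalytic OsO4 with NMO dihydroxylates C3=C4 anti to the acetal to give the cis-diol F6.
  - SO2Cl2 and Et3N close the 3,4-cyclic sulfate F7.
  - Sodium benzoate in DMF attacks the allylic C3 from the lower face with inversion to give the sodium 4-sulfate F8.
  - Catalytic H2SO4 with one equivalent of water in THF cleaves the sulfate ester to give the 3-benzoate F9.
  - Excess DIBAL-H reduces the methyl ester and cleaves the benzoate in one operation to give 6.

**Step 4.**
- *Risk:* hydride or Lewis-acid attack on the vinyl oxirane (SN2′ reduction or rearrangement) in competition with the ester reduction.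
- *Fallback:* it sets out from 4 and comes back at 6.
  - The oxirane is opened first with water under mild acid catalysis (HClO4 cat., THF–H2O, rt) to give the diol ester F10. Base is avoided because of the ester.
  - Excess DIBAL-H then reduces the ester of this oxirane-free compound to give 6.

## Further compounds

F1 | step 1 | iodobenzene | Ic1ccccc1
F2 | step 1 | (1S,2S)-3-iodocyclohexa-3,5-diene-1,2-diol | IC1=CC=C[C@H](O)[C@@H]1O
F3 | step 1 | (3aS,7aS)-4-iodo-2,2-dimethyl-3a,7a-dihydro-1,3-benzodioxole | IC1=CC=C[C@@H]2OC(C)(C)O[C@H]12
F4 | step 6 | [(3R,4R,5R,6R)-3,4-epoxy-5,6-(isopropylidenedioxy)cyclohex-1-en-1-yl]methyl benzoate | O=C(OCC1=C[C@H]3O[C@H]3[C@@H]2OC(C)(C)O[C@H]12)c1ccccc1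
F5 | step 6 | 5,6-O-dibutylstannylene acetal of 8 | O=C(OCC1=C[C@H](O)[C@@H](O)[C@@H]2O[Sn](CCCC)(CCCC)O[C@H]12)c1ccccc1
F6 | step 3 | methyl (3R,4R,5S,6R)-3,4-dihydroxy-5,6-(isopropylidenedioxy)cyclohex-1-ene-1-carboxylate | COC(=O)C1=C[C@@H](O)[C@@H](O)[C@@H]2OC(C)(C)O[C@H]12
F7 | step 3 | 3,4-cyclic sulfate of F6 (sulfate on the face opposite to the acetal) | COC(=O)C1=C[C@H]3OS(=O)(=O)O[C@H]3[C@@H]2OC(C)(C)O[C@H]12
F8 | step 3 | sodium 4-sulfate of methyl (3S,4R,5S,6R)-3-(benzoyloxy)-4-hydroxy-5,6-(isopropylidenedioxy)cyclohex-1-ene-1-carboxylate | COC(=O)C1=C[C@H](OC(=O)c3ccccc3)[C@@H](OS(=O)(=O)[O-])[C@@H]2OC(C)(C)O[C@H]12.[Na+]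
F9 | step 3 | methyl (3S,4R,5S,6R)-3-(benzoyloxy)-4-hydroxy-5,6-(isopropylidenedioxy)cyclohex-1-ene-1-carboxylate | COC(=O)C1=C[C@H](OC(=O)c3ccccc3)[C@@H](O)[C@@H]2OC(C)(C)O[C@H]12
F10 | step 4 | methyl (3S,4R,5S,6R)-3,4-dihydroxy-5,6-(isopropylidenedioxy)cyclohex-1-ene-1-carboxylate | COC(=O)C1=C[C@H](O)[C@@H](O)[C@@H]2OC(C)(C)O[C@H]12
A1 | alternative 1 | 1,7-diene for ring-closing metathesis, O3,O4,O6-tris(tert-butyldimethylsilyl) ether with benzoates on O5 and O7 | C=C[C@H](O[Si](C)(C)C(C)(C)C)[C@@H](O[Si](C)(C)C(C)(C)C)[C@H](OC(=O)c1ccccc1)[C@@H](C(=C)COC(=O)c1ccccc1)O[Si](C)(C)C(C)(C)C
A2 | alternative 2 | (−)-shikimic acid, (3R,4S,5R)-3,4,5-trihydroxycyclohex-1-ene-1-carboxylic acid | O=C(O)C1=C[C@@H](O)[C@@H](O)[C@H](O)C1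
A3 | alternative 2 | methyl (3S,4R,5R,6R)-3,4,5,6-tetrahydroxycyclohex-1-ene-1-carboxylate | COC(=O)C1=C[C@H](O)[C@@H](O)[C@H](O)[C@@H]1O
A4 | alternative 3 | meta,para arene oxide of benzyl benzoate (oxirane on C4/C5, upper face) | O=C(OCC1=C[C@@H]2O[C@@H]2C=C1)c1ccccc1
A5 | alternative 3 | [(3R,4R)-3-(benzoyloxy)-4-hydroxycyclohexa-1,5-dien-1-yl]methyl benzoate | O=C(OCC1=C[C@@H](OC(=O)c2ccccc2)[C@H](O)C=C1)c1ccccc1
A6 | alternative 3 | C3,C6-endoperoxide of A5 (peroxide bridge on the face of O5) | O=C(OCC1=C[C@@H]2OO[C@H]1[C@@H](OC(=O)c3ccccc3)[C@@H]2O)c1ccccc1
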